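## Retrosynthetic overview
1. Last C–O bond: the ring B phenol comes from an aryl bromide. It is reached through a transient seven-membered lactone with the ring A carboxylate, which is opened again in the same flask.
2. The ring B aldehyde comes from a second, equivalent bromide (Br/Mg exchange, then DMF). Ring B is therefore bought as symmetrical 2,6-dibromo-4-methylphenol and no regiochemical question arises.
3. The (S)-carbinol comes from a ring A aldehyde by catalytic asymmetric isobutyl addition, before any ring B aldehyde exists.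
4. Key disconnection: the diaryl ether C–O bond, made by SNAr of the dibromophenol on 6-fluoro-3-formyl-2-methoxybenzoic acid (fluoride para to CHO). That acid comes from 4-fluoro-2-methoxybenzaldehyde by masked-aldehyde ortho-lithiation and CO2.
5. Ring order: both benzene rings are purchased. The only ring formed is the transient lactone of line 1.

Assumption: the stereocentre in the given SMILES is (S), and (S)-BINOL/Ti(OiPr)4 is taken to attack the Si face as it does with simple benzaldehydes; (R)-BINOL is equally available if the sense is reversed.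

## Route

Step 1
Reactants: 1 4-fluoro-2-methoxybenzaldehyde
Product: 5 6-fluoro-3-formyl-2-methoxybenzoic acid, via lithium amino alkoxide 2 (not isolated), via aryllithium 3 (not isolated), via dilithium carboxylate 4 (not isolated)
Conditions: 1-methylpiperazine (1.1 equiv), n-BuLi (1.05 equiv), THF, −78 to −20 °C; add 1; s-BuLi (1.3 equiv), TMEDA, −78 °C, 1 h; CO2 gas, −78 to 0 °C; 1 M HCl
Reagents that add atoms: carbon dioxide O=C=O
Why: In this Comins-type in situ protection followed by directed ortho-lithiation and carboxylation, the lithium amide adds to the aldehyde to give an amino alkoxide that is inert to s-BuLi and only weakly directing, so lithiation takes the most acidic C–H between F and OMe (held at −78 °C to avoid aryne formation), and acid work-up returns the aldehyde.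

Step 2
Reactants: 5 6-fluoro-3-formyl-2-methoxybenzoic acid; 6 2,6-dibromo-4-methylphenol
Product: 7 6-(2,6-dibromo-4-methylphenoxy)-3-formyl-2-methoxybenzoic acid
Conditions: Cs2CO3 (2.5 equiv), DMSO, 120 °C, 16 h; 1 M HCl
Reagents that add atoms: none
Why: This nucleophilic aromatic substitution (addition–elimination) works because the fluoride is para to the formyl group, which carries the charge of the Meisenheimer intermediate, because fluorobenzaldehydes accept even 2,6-dihalophenoxides under carbonate/dipolar aprotic conditions, and because the symmetrical phenol 6 can give only one ether.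

Step 3
Reactants: 7 6-(2,6-dibromo-4-methylphenoxy)-3-formyl-2-methoxybenzoic acid; 8 isobutylmagnesium bromide
Product: 9 6-(2,6-dibromo-4-methylphenoxy)-3-[(1S)-1-hydroxy-3-methylbutyl]-2-methoxybenzoic acid
Conditions: 8 (3.2 equiv) premixed with bis[2-(dimethylamino)ethyl] ether (3.2 equiv); Ti(OiPr)4 (4 equiv), (S)-BINOL (15 mol %), toluene/Et2O, 0 °C; cold 1 M HCl
Reagents that add atoms: none
Why: In this catalytic enantioselective 1,2-addition of a Grignard-derived alkyltitanium reagent to an aryl aldehyde, one equivalent of reagent removes the acid proton, the chelating diamine ether suppresses the racemic Grignard background, the aryl bromides are inert, and the (S)-BINOL/Ti(OiPr)4 complex delivers isobutyl to the Si face to set the (S)-carbinol.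

Step 4
Reactants: 9 6-(2,6-dibromo-4-methylphenoxy)-3-[(1S)-1-hydroxy-3-methylbutyl]-2-methoxybenzoic acid
Product: 12 6-(2-bromo-6-formyl-4-methylphenoxy)-3-[(1S)-1-hydroxy-3-methylbutyl]-2-methoxybenzoic acid, via aryl Grignard 10 (not isolated), via hemiaminal magnesium alkoxide 11 (not isolated)
Conditions: iPrMgCl (2.1 equiv), THF, −20 °C; iPrMgCl·LiCl (1.5 equiv), 0 to 23 °C, 4 h; DMF (5 equiv), 0 °C; cold 1 M HCl
Reagents that add atoms: N,N-dimethylformamide CN(C)C=O
Why: In this bromine–magnesium exchange and Bouveault formylation, the two acidic protons are removed first, one of the two equivalent C–Br bonds ortho to the ether oxygen exchanges, the now anionic ring resists a second exchange, the magnesium carboxylate is not attacked by the aryl Grignard (an ester would close to a xanthone), and the stereocentre rides through as its alkoxide.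

Step 5
Reactants: 12 6-(2-bromo-6-formyl-4-methylphenoxy)-3-[(1S)-1-hydroxy-3-methylbutyl]-2-methoxybenzoic acid
Product: 14 tenellic acid B, via depsidone lactone 13 (not isolated)
Conditions: CuI (10 mol %), 3,4,7,8-tetramethyl-1,10-phenanthroline (20 mol %), Cs2CO3 (2.2 equiv), DMSO, 80 °C, argon; then LiOH (3 equiv), H2O, 23 °C, 30 min; cold 1 M HCl to pH 3
Reagents that add atoms: lithium hydroxide [Li+].[OH-]
Why: Proposed new method: a carboxylate-relay hydroxylation in which the cesium carboxylate of 12 binds monovalent copper and, together with the diaryl ether oxygen, holds it next to the C–Br bond, so that oxidative addition to an aryl trivalent copper carboxylate and C–O reductive elimination close the unstrained seven-membered aryl ester 13 under carbonate base that spares the aldehyde, after which hydroxide opens this activated lactone at the acyl carbon at room temperature and leaves the oxygen on ring B; the closest known reaction types are the copper-catalysed Ullmann-type lactonisation of 2'-halobiaryl-2-carboxylic acids to six-membered benzocoumarins and the copper-catalysed hydroxylation of aryl bromides, and a seven-membered relay across a diaryl ether has not been shown.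

## Compound list
1 | 4-fluoro-2-methoxybenzaldehyde | COc1cc(F)ccc1C=O | starting material
2 | lithium (4-fluoro-2-methoxyphenyl)(4-methylpiperazin-1-yl)methanolate (hemiaminal carbon unassigned) | COc1cc(F)ccc1C(O[Li])N1CCN(C)CC1 | intermediate
3 | 3-lithio derivative of 2 (Li on the ring carbon between F and OMe) | COc1c([Li])c(F)ccc1C(O[Li])N1CCN(C)CC1 | intermediate
4 | lithium 6-fluoro-2-methoxy-3-[(lithiooxy)(4-methylpiperazin-1-yl)methyl]benzoate | COc1c(C(=O)O[Li])c(F)ccc1C(O[Li])N1CCN(C)CC1 | intermediate
5 | 6-fluoro-3-formyl-2-methoxybenzoic acid | COc1c(C=O)ccc(F)c1C(=O)O | intermediate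
6 | 2,6-dibromo-4-methylphenol | Cc1cc(Br)c(O)c(Br)c1 | starting material
7 | 6-(2,6-dibromo-4-methylphenoxy)-3-formyl-2-methoxybenzoic acid | COc1c(C=O)ccc(Oc2c(Br)cc(C)cc2Br)c1C(=O)O | intermediate
8 | isobutylmagnesium bromide (2 M in Et2O) | CC(C)C[Mg]Br | starting material
9 | 6-(2,6-dibromo-4-methylphenoxy)-3-[(1S)-1-hydroxy-3-methylbutyl]-2-methoxybenzoic acid | COc1c([C@@H](O)CC(C)C)ccc(Oc2c(Br)cc(C)cc2Br)c1C(=O)O | intermediate
10 | aryl Grignard of 9 (MgCl in place of one Br; carboxylate and alkoxide as chloromagnesium salts) | COc1c([C@@H](O[Mg]Cl)CC(C)C)ccc(Oc2c(Br)cc(C)cc2[Mg]Cl)c1C(=O)O[Mg]Cl | intermediate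
11 | DMF adduct of 10 (ring B carries CH(OMgCl)NMe2, carbon unassigned) | COc1c([C@@H](O[Mg]Cl)CC(C)C)ccc(Oc2c(Br)cc(C)cc2C(O[Mg]Cl)N(C)C)c1C(=O)O[Mg]Cl | intermediate
12 | 6-(2-bromo-6-formyl-4-methylphenoxy)-3-[(1S)-1-hydroxy-3-methylbutyl]-2-methoxybenzoic acid | COc1c([C@@H](O)CC(C)C)ccc(Oc2c(Br)cc(C)cc2C=O)c1C(=O)O | intermediate
13 | depsidone lactone: 2-[(1S)-1-hydroxy-3-methylbutyl]-1-methoxy-8-methyl-11-oxo-11H-dibenzo[b,e][1,4]dioxepine-6-carbaldehyde | COc1c([C@@H](O)CC(C)C)ccc2Oc3c(C=O)cc(C)cc3OC(=O)c12 | intermediate
14 | tenellic acid B: 6-(2-formyl-6-hydroxy-4-methylphenoxy)-3-[(1S)-1-hydroxy-3-methylbutyl]-2-methoxybenzoic acid | COc1c([C@@H](O)CC(C)C)ccc(Oc2c(O)cc(C)cc2C=O)c1C(=O)O | target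

## Step count and risks
Total step count: 5. Longest linear sequence: 5.

**Step 5 (the new step).**
- Risk: closure through the large copper chelate may be slower than hydrodebromination or loss of CO2.
- Fallback (known chemistry): it sets out from 12. Miyaura borylation (B2pin2, Pd(dppf)Cl2, KOAc, dioxane, 90 °C) gives the pinacol boronate 6-[2-formyl-4-methyl-6-(4,4,5,5-tetramethyl-1,3,2-dioxaborolan-2-yl)phenoxy]-3-[(1S)-1-hydroxy-3-methylbutyl]-2-methoxybenzoic acid F5. Oxidation of its C–B bond with N-methylmorpholine N-oxide (THF, 50 °C) leaves the aldehyde alone and comes back to the route at 14.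

**Step 2.**
- Risk: a weak, doubly ortho-hindered phenoxide meets a fluoride that sits next to an anionic carboxylate.
- Fallback: it sets out from 5. Allyl bromide/K2CO3 in DMF gives allyl 6-fluoro-3-formyl-2-methoxybenzoate F1, whose fluoride is now activated by an ortho ester as well as the para aldehyde. SNAr with 6 (K2CO3, DMF, 80 °C) gives allyl 6-(2,6-dibromo-4-methylphenoxy)-3-formyl-2-methoxybenzoate F2. Allyl transfer with Pd(PPh3)4 and sodium 4-methylbenzenesulfinate (THF/MeOH, 23 °C) comes back at 7.

**Step 3.**
- Risk: the free acid (as a titanium or magnesium carboxylate) and the ortho-methoxy group may erode the enantioselectivity.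
- Fallback: it sets out from 7. Uncatalysed addition of 8 (2.2 equiv, THF, −78 °C) gives racemic 6-(2,6-dibromo-4-methylphenoxy)-3-(1-hydroxy-3-methylbutyl)-2-methoxybenzoic acid F3. MnO2 in CH2Cl2 gives the ketone 6-(2,6-dibromo-4-methylphenoxy)-2-methoxy-3-(3-methylbutanoyl)benzoic acid F4. Noyori asymmetric transfer hydrogenation with RuCl[(S,S)-TsDPEN](p-cymene) in HCO2H/Et3N tolerates carboxylic acids and comes back at 9.

## Further compounds
F1 | step 2 | allyl 6-fluoro-3-formyl-2-methoxybenzoate | C=CCOC(=O)c1c(F)ccc(C=O)c1OC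
F2 | step 2 | allyl 6-(2,6-dibromo-4-methylphenoxy)-3-formyl-2-methoxybenzoate | C=CCOC(=O)c1c(Oc2c(Br)cc(C)cc2Br)ccc(C=O)c1OC
F3 | step 3 | racemic 6-(2,6-dibromo-4-methylphenoxy)-3-(1-hydroxy-3-methylbutyl)-2-methoxybenzoic acid | COc1c(C(O)CC(C)C)ccc(Oc2c(Br)cc(C)cc2Br)c1C(=O)O
F4 | step 3 | 6-(2,6-dibromo-4-methylphenoxy)-2-methoxy-3-(3-methylbutanoyl)benzoic acid | COc1c(C(=O)CC(C)C)ccc(Oc2c(Br)cc(C)cc2Br)c1C(=O)O
F5 | step 5 | 6-[2-formyl-4-methyl-6-(4,4,5,5-tetramethyl-1,3,2-dioxaborolan-2-yl)phenoxy]-3-[(1S)-1-hydroxy-3-methylbutyl]-2-methoxybenzoic acid | COc1c([C@@H](O)CC(C)C)ccc(Oc2c(B3OC(C)(C)C(C)(C)O3)cc(C)cc2C=O)c1C(=O)O
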